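The ten-membered carbocycle hides a carvone ring: C1–C6, with the Z C4=C5 alkene, the C3 oxygen and the C10/C9/C14 isopropenyl unit on C1, is an oxygenated p-menthane that is merely opened between C1 and C6 and spanned by C7–C8. The route therefore rests on an anionic oxy-Cope ring expansion of a cyclohexenol whose C6 carries, trans to the C1 isopropenyl group, an (E)-1-silylbuta-1,3-dien-2-yl unit (C8=C7 with the C11=C12 vinyl on C7). One [3,3] shift breaks C1–C6, forms C8–C9, and sets C8 (as C–Si, later C–O), the E C1(10) alkene and the ring size; lactone, methylene, ester and oxirane follow.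

Key step: step 9

Remark: atoms carry the germacrane numbering of the target throughout, also in the six-membered precursors (C3 carbinol, C4 methyl-bearing, C1 isopropenyl-bearing; C11–C13 lactone carbons, C14 on C10, C15 on C4); α is the ring face of H7, β the opposite face.

Step 1
Reactants: 1 (R)-(−)-carvone
Product: 2 (1R,5R)-cis-carveol
Conditions: NaBH4, CeCl3·7H2O, MeOH, 0 °C
Reagents that add atoms: none
Why: Luche 1,2-reduction: axial hydride delivery to the cerium-activated half-chair enone should give the equatorial alcohol, i.e. the new C3 carbinol centre with OH cis to the isopropenyl group, the epimer needed for the inversion that follows.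

Step 2
Reactants: 2 (1R,5R)-cis-carveol
Product: 4 (1S,5R)-trans-carveol, via trans-carveyl 4-nitrobenzoate 3 (not isolated)
Conditions: PPh3, DIAD, 4-nitrobenzoic acid, THF, 0 °C to rt; then K2CO3, MeOH, rt
Reagents that add atoms: 4-nitrobenzoic acid, OC(=O)c1ccc(cc1)[N+](=O)[O-]
Why: Mitsunobu reaction: the alkoxyphosphonium of the allylic alcohol is displaced by the carboxylate with SN2 inversion, which sets C3 in the 3S (3β) configuration of the target, and methanolysis of the activated ester in the same flask frees the trans alcohol.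

Step 3
Reactants: 4 (1S,5R)-trans-carveol
Product: 5 (1S,5R)-trans-carveol 4-methoxybenzyl ether
Conditions: NaH, 4-methoxybenzyl chloride, tetrabutylammonium iodide (catalytic), THF/DMF, 0 °C to rt
Reagents that add atoms: 4-methoxybenzyl chloride, COc1ccc(CCl)cc1
Why: Williamson etherification of the sodium alkoxide with the benzylic chloride; the ether should survive every basic, hydridic and organometallic step ahead, is removed oxidatively at the end, and no stereocentre is involved.

Step 4
Reactants: 5 (1S,5R)-trans-carveol 4-methoxybenzyl ether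
Product: 6 4,5-epoxide of 5 (oxirane anti to the C3 ether and syn to isopropenyl)
Conditions: mCPBA (1.0 equiv), NaHCO3, CH2Cl2, −15 to 0 °C
Reagents that add atoms: 3-chloroperoxybenzoic acid (mCPBA), OOC(=O)c1cccc(Cl)c1
Why: Prilezhaev epoxidation: the trisubstituted ring alkene is more nucleophilic than the 1,1-disubstituted isopropenyl alkene and is attacked anti to the pseudoaxial C3 ether, which places the oxirane syn to the isopropenyl group, the arrangement that opens diaxially at C5; the two oxirane centres are erased again in steps 5 and 6.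

Step 5
Reactants: 6 4,5-epoxide of 5
Product: 9 (1S,4S,6S)-6-(4-methoxybenzyloxy)-1-methyl-4-(prop-1-en-2-yl)cyclohex-2-en-1-ol (tertiary C4 alcohol with C5=C6), via hydroxy selenide 7 (not isolated), via selenoxide 8 (not isolated)
Conditions: (PhSe)2, NaBH4, EtOH, rt to 60 °C; then 30% H2O2, THF, 0 °C to rt
Reagents that add atoms: none
Why: Epoxide opening by selenolate followed by selenoxide syn-elimination: the soft nucleophile attacks the secondary oxirane carbon C5 trans-diaxially (Fürst–Plattner rule) and, since C4 bears no hydrogen, the selenoxide can only eliminate toward C6, which should give the tertiary C4 allylic alcohol with the alkene moved to C5=C6.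

Step 6
Reactants: 9 tertiary allylic alcohol
Product: 10 (4S,6R)-4-(4-methoxybenzyloxy)-3-methyl-6-(prop-1-en-2-yl)cyclohex-2-en-1-one
Conditions: pyridinium chlorochromate C5H5NH[CrO3Cl], 4 Å molecular sieves, CH2Cl2, rt
Reagents that add atoms: pyridinium chlorochromate, [O-][Cr](=O)(=O)Cl.c1cc[nH+]cc1
Why: Oxidative 1,3-transposition of a tertiary allylic alcohol (Babler–Dauben oxidation): the chromate ester shifts from C4 to C6 and is oxidised there, which restores the C4=C5 alkene and creates the C6 ketone, while the neighbouring C1 centre should not be enolised under these non-basic conditions.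

Step 7
Reactants: 10 enone + 11 ethynyl(dimethyl)phenylsilane
Product: 13 (1R,4S,6R)-1-{[dimethyl(phenyl)silyl]ethynyl}-4-(4-methoxybenzyloxy)-3-methyl-6-(prop-1-en-2-yl)cyclohex-2-en-1-ol, via lithium silylacetylide 12 (not isolated)
Conditions: 11, n-BuLi, THF, −78 °C; anhydrous CeCl3, −78 °C; then 10, −78 °C; NH4Cl aq
Reagents that add atoms: none
Why: 1,2-Addition of an organocerium acetylide: the weakly basic cerium reagent adds to the carbonyl without enolising C1 and should approach anti to the adjacent isopropenyl group (as hydride and alkenylmetal reagents do with isopiperitenone), so the new C6 carbinol centre carries the alkynyl group trans to isopropenyl, and any C6 epimer is removed by chromatography.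

Step 8
Reactants: 13 propargylic alcohol + 14 vinylmagnesium chloride
Product: 16 (1R,4S,6R)-1-{(1E)-1-[dimethyl(phenyl)silyl]buta-1,3-dien-2-yl}-4-(4-methoxybenzyloxy)-3-methyl-6-(prop-1-en-2-yl)cyclohex-2-en-1-ol, via cyclic alkenylmagnesium alkoxide 15 (not isolated)
Conditions: CH2=CHMgCl (5 equiv), THF/toluene, 70 °C; then NH4Cl aq, 0 °C
Reagents that add atoms: none
Why: Alkoxide-directed anti-carbomagnesiation of a propargylic alcohol: the magnesium alkoxide delivers a second vinyl Grignard so that vinyl adds to C7 and magnesium to C8 within a five-membered chelate, where silicon also stabilises the α-magnesio carbon, and protonolysis with retention leaves hydrogen cis and silicon trans to C6 (E vinylsilane).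

Step 9
Reactants: 16 dienyl cyclohexenol
Product: 19 (1(10)E,4Z)-3β-(4-methoxybenzyloxy)-8β-[dimethyl(phenyl)silyl]-13-norgermacra-1(10),4,11-trien-6-one (7αH; 3S,7S,8R), via potassium alkoxide 17 (not isolated), via potassium dienolate 18 (not isolated)
Conditions: KH, 18-crown-6, THF, 0 °C to rt; then cannulated into AcOH/THF, −78 °C
Reagents that add atoms: none
Why: Deprotonation with KH in the presence of 18-crown-6 frees the tertiary oxyanion, and the anionic oxy-Cope [3,3] shift then runs through a chair made of C8, C7, C6, C1, C10 and C9: the C1–C6 ring bond is cleaved while C8 bonds to C9, and the potassium dienolate so formed takes up a proton at C7 when it is run into cold acetic acid. The nearest precedent is the anionic oxy-Cope ring expansion of trans-1,2-dialkenylcyclohexenols made from isopiperitenone-type enones, which gives cyclodeca-1,5-dienones of the germacrane family. The ten-membered ring arises by four-atom ring expansion of the six-membered ring, not by joining two chain ends, so concentration is uncritical and the former cyclohexene alkene can only appear as the Z C4=C5 alkene. C8 is fixed by the E vinylsilane (silicon equatorial in the chair) in concert with the carvone-derived C1 centre, which decides which chair exists; the equatorial C1–C2 bond gives the E C1(10) alkene; C7 results from protonation of the dienolate on its peripheral face, the inner face being screened by the C1(10) alkene. What the step needs is the one chair in which the C6–C5 and C1–C2 ring bonds and the silyl group are all equatorial, and this is secured by the trans-diequatorial alkenyl groups set in step 7 and the E vinylsilane set in step 8, while the cold inverse quench favours α- over γ-protonation. Because silicon lies across the C7=C8 bond from the oxyanion it cannot shift to oxygen, and a C–Si bond, unlike a C–O bond, is not expelled from the neighbouring enolate, whose formation also makes the shift irreversible.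

Step 10
Reactants: 19 ten-membered ketone
Product: 20 (1(10)E,4Z)-3β-(4-methoxybenzyloxy)-8β-[dimethyl(phenyl)silyl]-13-norgermacra-1(10),4,11-trien-6α-ol (3S,6R,7S,8R)
Conditions: NaBH4, CeCl3·7H2O, MeOH/THF, −78 °C
Reagents that add atoms: none
Why: Luche 1,2-reduction of a medium-ring enone: in the cold, weakly acidic cerium medium the β,γ-vinyl ketone should not isomerise, and hydride attacks C6 from the peripheral face of the ring conformer left by the rearrangement, which sets the 6α (6R) alcohol with H6 and H7 anti, as the trans lactone needs.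

Step 11
Reactants: 20 allylic alcohol
Product: 22 (1(10)E,4Z)-3β-(4-methoxybenzyloxy)-8β-[dimethyl(phenyl)silyl]-13-norgermacra-1(10),4-diene-6α,12-diol, via bis(9-BBN) adduct 21 (not isolated)
Conditions: 9-borabicyclo[3.3.1]nonane (9-BBN, 3 equiv), THF, 0 °C to rt; then NaBO3·4H2O, H2O, rt
Reagents that add atoms: sodium perborate (NaBO3·4H2O), [Na+].[Na+].O[B-]1(O)OO[B-](O)(O)OO1
Why: Hydroboration–oxidation: 9-BBN adds only to the monosubstituted vinyl group, boron to the terminal C12, the trisubstituted ring alkenes being far slower, and perborate oxidises the C–B bonds with retention without touching the unactivated C–Si bond.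

Step 12
Reactants: 22 diol
Product: 24 (1(10)E,4Z)-3β-(4-methoxybenzyloxy)-8β-[dimethyl(phenyl)silyl]-13-norgermacra-1(10),4-dien-6α,12-olide (trans-fused γ-lactone; 3S,6R,7S,8R), via lactol 23 (not isolated)
Conditions: TEMPO (20 mol %), PhI(OAc)2, CH2Cl2, rt
Reagents that add atoms: none
Why: Oxoammonium-mediated oxidative lactonisation: the primary C12 alcohol is oxidised to the aldehyde, the C6 hydroxyl closes the five-membered lactol and this is oxidised to the trans-fused γ-lactone; because the C8 oxygen is still masked as silicon, only the 6,12-lactone can form and no stereocentre changes.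

Step 13
Reactants: 24 silyl lactone
Product: 26 (1(10)E,4Z)-8β-hydroxy-3β-(4-methoxybenzyloxy)-13-norgermacra-1(10),4-dien-6α,12-olide (3S,6R,7R,8R), via phenoxysilane 25 (not isolated)
Conditions: t-BuOOH (in decane) and KH premixed in N-methylpyrrolidone, 0 °C; then 24, rt; then Bu4NF, 60 °C; pH 5 buffer
Reagents that add atoms: tert-butyl hydroperoxide, CC(C)(C)OO
Why: Fleming–Tamao oxidation in its basic, nucleophilic-peroxide form: tert-butylperoxide adds to silicon, phenyl and then C8 migrate from silicon to oxygen, the alkyl shift with retention, and fluoride frees the 8β (8R) alcohol, so that no acid or electrophilic oxidant meets the two trisubstituted ring alkenes.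

Step 14
Reactants: 26 hydroxy lactone
Product: 27 (1(10)E,4Z)-8β-(tert-butyldimethylsilyloxy)-3β-(4-methoxybenzyloxy)-13-norgermacra-1(10),4-dien-6α,12-olide
Conditions: t-BuMe2SiOTf, 2,6-lutidine, CH2Cl2, −78 to 0 °C
Reagents that add atoms: tert-butyldimethylsilyl trifluoromethanesulfonate, CC(C)(C)[Si](C)(C)OS(=O)(=O)C(F)(F)F
Why: Silyl ether formation with the silyl triflate and a hindered base: the C8 hydroxyl is capped so that its alkoxide cannot attack the lactone carbonyl (lactone migration to C8) during the enolate chemistry of step 15.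

Step 15
Reactants: 27 silyl-protected lactone
Product: 30 (1(10)E,4Z)-8β-(tert-butyldimethylsilyloxy)-3β-(4-methoxybenzyloxy)germacra-1(10),4,11(13)-trien-6α,12-olide, via Mannich base 28 (not isolated), via trimethylammonium iodide 29 (not isolated)
Conditions: LiN(iPr)2, THF, −78 °C; dimethyl(methylidene)ammonium iodide, −78 to 0 °C; then iodomethane, MeOH, rt; then NaHCO3 aq, CH2Cl2, rt
Reagents that add atoms: dimethyl(methylidene)ammonium iodide, C=[N+](C)C.[I-]
Why: Eschenmoser methylenation: the lithium lactone enolate undergoes a Mannich reaction with the iminium salt, quaternisation and bicarbonate-induced E1cB loss of trimethylamine give the exocyclic C11=C13 alkene, and C7 is not deprotonated, so no stereocentre is touched.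

Step 16
Reactants: 30 silyl-protected methylene lactone
Product: 31 (1(10)E,4Z)-8β-hydroxy-3β-(4-methoxybenzyloxy)germacra-1(10),4,11(13)-trien-6α,12-olide (3S,6R,7R,8R)
Conditions: HF·pyridine, pyridine, THF, 0 °C to rt
Reagents that add atoms: none
Why: Fluoride-mediated desilylation with pyridine-buffered hydrogen fluoride, mild enough to leave the 4-methoxybenzyl ether, the diene and the Michael-acceptor lactone untouched.

Step 17
Reactants: 32 angelic acid
Product: 33 (Z)-2-methylbut-2-en-1-ol
Conditions: LiAlH4, Et2O, 0 °C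
Reagents that add atoms: none
Why: Hydride reduction of the carboxylic acid through its aluminium carboxylate to the primary allylic alcohol; the aluminate reduces only the carbonyl, so the Z alkene is kept.

Step 18
Reactants: 33 (Z)-2-methylbut-2-en-1-ol
Product: 34 [(2S,3R)-2,3-dimethyloxiran-2-yl]methanol
Conditions: Ti(OiPr)4 (10 mol %), L-(+)-diethyl tartrate (12 mol %), t-BuOOH, 4 Å molecular sieves, CH2Cl2, −20 °C
Reagents that add atoms: tert-butyl hydroperoxide, CC(C)(C)OO
Why: Sharpless asymmetric epoxidation: the titanium complex of the natural (R,R)-tartrate delivers the peroxide oxygen to the alkene face that gives the (2S,3R)-epoxy alcohol, both centres being formed together and their cis relation following from the Z alkene.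

Step 19
Reactants: 34 epoxy alcohol
Product: 35 (2R,3R)-2,3-dimethyloxirane-2-carboxylic acid
Conditions: RuCl3·xH2O (2 mol %), NaIO4, MeCN/EtOAc/H2O, rt
Reagents that add atoms: water, O
Why: Ruthenium tetroxide oxidation, generated catalytically from RuCl3 and periodate, of the primary alcohol through the aldehyde hydrate to the acid; the oxirane is inert and the change of the C2 descriptor from S to R is only a change of priorities.

Step 20
Reactants: 31 hydroxy methylene lactone + 35 (2R,3R)-2,3-dimethyloxirane-2-carboxylic acid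
Product: 37 (1(10)E,4Z)-8β-[(2R,3R)-2,3-dimethyloxirane-2-carbonyloxy]-3β-(4-methoxybenzyloxy)germacra-1(10),4,11(13)-trien-6α,12-olide, via mixed anhydride 36 (not isolated)
Conditions: 35, 2,4,6-trichlorobenzoyl chloride, Et3N, toluene, rt; then 31, DMAP, rt to 40 °C
Reagents that add atoms: none
Why: Yamaguchi esterification: the mixed anhydride and then the acylpyridinium acylate the hindered 8β alcohol with retention at C8, and the acid, which has no α-hydrogen, cannot epimerise or isomerise as an angelate would.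

Step 21
Reactants: 37 diene ester
Product: 38 (4Z)-1β,10α-epoxy-8β-[(2R,3R)-2,3-dimethyloxirane-2-carbonyloxy]-3β-(4-methoxybenzyloxy)germacra-4,11(13)-dien-6α,12-olide (1R,10R)
Conditions: mCPBA (1.1 equiv), NaHCO3, CH2Cl2, 0 °C
Reagents that add atoms: 3-chloroperoxybenzoic acid (mCPBA), OOC(=O)c1cccc(Cl)c1
Why: Prilezhaev epoxidation: the strained E C1(10) alkene is the most nucleophilic one (C4=C5 carries two allylic oxygens, C11=C13 is conjugated) and in the ten-membered ring only its peripheral face is open, which in the preferred conformer of the lactone-fused ring (C14 on the β face) should give the 1β,10α (1R,10R) oxirane, as peracids do with related germacra-1(10)-en-6,12-olides.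

Step 22
Reactants: 38 4-methoxybenzyl ether of the target
Product: 39 CNP0268255.1 [(4Z)-1β,10α-epoxy-3β-hydroxy-8β-[(2R,3R)-2,3-dimethyloxirane-2-carbonyloxy]germacra-4,11(13)-dien-6α,12-olide]
Conditions: DDQ, CH2Cl2/pH 7 phosphate buffer, 0 °C
Reagents that add atoms: none
Why: Oxidative cleavage of the 4-methoxybenzyl ether by DDQ (benzylic hydride abstraction, then hydrolysis of the oxocarbenium ion) under buffered neutral conditions, which should spare both oxiranes, the ester and the methylene lactone.

Compound list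
1 | (R)-(−)-carvone | CC1=CC[C@H](CC1=O)C(C)=C | starting material
2 | (1R,5R)-cis-carveol | CC(=C)[C@@H]1CC=C(C)[C@H](O)C1 | intermediate
3 | (1S,5R)-trans-carveyl 4-nitrobenzoate | CC(=C)[C@@H]1CC=C(C)[C@@H](OC(=O)c2ccc(cc2)[N+](=O)[O-])C1 | intermediate
4 | (1S,5R)-trans-carveol | CC(=C)[C@@H]1CC=C(C)[C@@H](O)C1 | intermediate
5 | (1S,5R)-trans-carveol 4-methoxybenzyl ether | CC(=C)[C@@H]1CC=C(C)[C@@H](OCc2ccc(OC)cc2)C1 | intermediate
6 | 4,5-epoxide of 5, oxirane anti to the C3 ether and syn to isopropenyl | CC(=C)[C@@H]1C[C@@H]2O[C@]2(C)[C@@H](OCc2ccc(OC)cc2)C1 | intermediate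
7 | hydroxy selenide (C4 tertiary OH, C5 phenylseleno, trans-diaxial) | CC(=C)[C@@H]1C[C@@H]([Se]c2ccccc2)[C@](C)(O)[C@@H](OCc2ccc(OC)cc2)C1 | intermediate
8 | selenoxide of 7 | CC(=C)[C@@H]1C[C@@H]([Se](=O)c2ccccc2)[C@](C)(O)[C@@H](OCc2ccc(OC)cc2)C1 | intermediate
9 | (1S,4S,6S)-6-(4-methoxybenzyloxy)-1-methyl-4-(prop-1-en-2-yl)cyclohex-2-en-1-ol | CC(=C)[C@@H]1C=C[C@](C)(O)[C@@H](OCc2ccc(OC)cc2)C1 | intermediate
10 | (4S,6R)-4-(4-methoxybenzyloxy)-3-methyl-6-(prop-1-en-2-yl)cyclohex-2-en-1-one | O=C1C=C(C)[C@@H](OCc2ccc(OC)cc2)C[C@@H]1C(C)=C | intermediate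
11 | ethynyl(dimethyl)phenylsilane | C#C[Si](C)(C)c1ccccc1 | starting material
12 | lithium [dimethyl(phenyl)silyl]acetylide | [Li]C#C[Si](C)(C)c1ccccc1 | intermediate
13 | (1R,4S,6R)-1-{[dimethyl(phenyl)silyl]ethynyl}-4-(4-methoxybenzyloxy)-3-methyl-6-(prop-1-en-2-yl)cyclohex-2-en-1-ol | O[C@]1(C#C[Si](C)(C)c2ccccc2)C=C(C)[C@@H](OCc2ccc(OC)cc2)C[C@@H]1C(C)=C | intermediate
14 | vinylmagnesium chloride | C=C[Mg]Cl | starting material
15 | cyclic alkenylmagnesium alkoxide (O–Mg–C8 chelate, vinyl on C7) | [Mg]1O[C@]2(C(C=C)=C1[Si](C)(C)c1ccccc1)C=C(C)[C@@H](OCc1ccc(OC)cc1)C[C@@H]2C(C)=C | intermediate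
16 | (1R,4S,6R)-1-{(1E)-1-[dimethyl(phenyl)silyl]buta-1,3-dien-2-yl}-4-(4-methoxybenzyloxy)-3-methyl-6-(prop-1-en-2-yl)cyclohex-2-en-1-ol | O[C@]1(/C(C=C)=C/[Si](C)(C)c2ccccc2)C=C(C)[C@@H](OCc2ccc(OC)cc2)C[C@@H]1C(C)=C | intermediate
17 | potassium alkoxide of 16 | [K+].[O-][C@]1(/C(C=C)=C/[Si](C)(C)c2ccccc2)C=C(C)[C@@H](OCc2ccc(OC)cc2)C[C@@H]1C(C)=C | intermediate
18 | potassium dienolate of 19 (C6 enolate, C6=C7 trans in the ring) | [K+].[O-]/C1=C(/C=C)[C@H]([Si](C)(C)c2ccccc2)C/C(C)=C/C[C@H](OCc2ccc(OC)cc2)/C(C)=C\1 | intermediate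
19 | (1(10)E,4Z)-3β-(4-methoxybenzyloxy)-8β-[dimethyl(phenyl)silyl]-13-norgermacra-1(10),4,11-trien-6-one | O=C1/C=C(/C)[C@@H](OCc2ccc(OC)cc2)C/C=C(C)/C[C@@H]([Si](C)(C)c2ccccc2)[C@H]1C=C | intermediate
20 | (1(10)E,4Z)-3β-(4-methoxybenzyloxy)-8β-[dimethyl(phenyl)silyl]-13-norgermacra-1(10),4,11-trien-6α-ol | O[C@@H]1/C=C(/C)[C@@H](OCc2ccc(OC)cc2)C/C=C(C)/C[C@@H]([Si](C)(C)c2ccccc2)[C@H]1C=C | intermediate
21 | bis(9-BBN) adduct of 20 (O6 borinate, C12 borane) | B1(C2CCCC1CCC2)O[C@@H]1/C=C(/C)[C@@H](OCc2ccc(OC)cc2)C/C=C(C)/C[C@@H]([Si](C)(C)c2ccccc2)[C@H]1CCB1C2CCCC1CCC2 | intermediate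
22 | (1(10)E,4Z)-3β-(4-methoxybenzyloxy)-8β-[dimethyl(phenyl)silyl]-13-norgermacra-1(10),4-diene-6α,12-diol | O[C@@H]1/C=C(/C)[C@@H](OCc2ccc(OC)cc2)C/C=C(C)/C[C@@H]([Si](C)(C)c2ccccc2)[C@H]1CCO | intermediate
23 | 6,12-lactol of 22 | OC1O[C@@H]2/C=C(/C)[C@@H](OCc3ccc(OC)cc3)C/C=C(C)/C[C@@H]([Si](C)(C)c3ccccc3)[C@H]2C1 | intermediate
24 | (1(10)E,4Z)-3β-(4-methoxybenzyloxy)-8β-[dimethyl(phenyl)silyl]-13-norgermacra-1(10),4-dien-6α,12-olide | O=C1O[C@@H]2/C=C(/C)[C@@H](OCc3ccc(OC)cc3)C/C=C(C)/C[C@@H]([Si](C)(C)c3ccccc3)[C@H]2C1 | intermediate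
25 | 8β-[dimethyl(phenoxy)silyl] analogue of 24 | O=C1O[C@@H]2/C=C(/C)[C@@H](OCc3ccc(OC)cc3)C/C=C(C)/C[C@@H]([Si](C)(C)Oc3ccccc3)[C@H]2C1 | intermediate
26 | (1(10)E,4Z)-8β-hydroxy-3β-(4-methoxybenzyloxy)-13-norgermacra-1(10),4-dien-6α,12-olide | O=C1O[C@@H]2/C=C(/C)[C@@H](OCc3ccc(OC)cc3)C/C=C(C)/C[C@@H](O)[C@H]2C1 | intermediate
27 | (1(10)E,4Z)-8β-(tert-butyldimethylsilyloxy)-3β-(4-methoxybenzyloxy)-13-norgermacra-1(10),4-dien-6α,12-olide | O=C1O[C@@H]2/C=C(/C)[C@@H](OCc3ccc(OC)cc3)C/C=C(C)/C[C@@H](O[Si](C)(C)C(C)(C)C)[C@H]2C1 | intermediate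
28 | 11-(dimethylaminomethyl) lactone (Mannich base of 27) | O=C1O[C@@H]2/C=C(/C)[C@@H](OCc3ccc(OC)cc3)C/C=C(C)/C[C@@H](O[Si](C)(C)C(C)(C)C)[C@H]2C1CN(C)C | intermediate
29 | trimethylammonium iodide of 28 | [I-].O=C1O[C@@H]2/C=C(/C)[C@@H](OCc3ccc(OC)cc3)C/C=C(C)/C[C@@H](O[Si](C)(C)C(C)(C)C)[C@H]2C1C[N+](C)(C)C | intermediate
30 | (1(10)E,4Z)-8β-(tert-butyldimethylsilyloxy)-3β-(4-methoxybenzyloxy)germacra-1(10),4,11(13)-trien-6α,12-olide | C=C1C(=O)O[C@@H]2/C=C(/C)[C@@H](OCc3ccc(OC)cc3)C/C=C(C)/C[C@@H](O[Si](C)(C)C(C)(C)C)[C@@H]12 | intermediate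
31 | (1(10)E,4Z)-8β-hydroxy-3β-(4-methoxybenzyloxy)germacra-1(10),4,11(13)-trien-6α,12-olide | C=C1C(=O)O[C@@H]2/C=C(/C)[C@@H](OCc3ccc(OC)cc3)C/C=C(C)/C[C@@H](O)[C@@H]12 | intermediate
32 | angelic acid, (Z)-2-methylbut-2-enoic acid | C/C=C(/C)C(=O)O | starting material
33 | (Z)-2-methylbut-2-en-1-ol | C/C=C(/C)CO | intermediate
34 | [(2S,3R)-2,3-dimethyloxiran-2-yl]methanol | OC[C@]1(C)O[C@@H]1C | intermediate
35 | (2R,3R)-2,3-dimethyloxirane-2-carboxylic acid | OC(=O)[C@]1(C)O[C@@H]1C | intermediate
36 | mixed anhydride of 35 with 2,4,6-trichlorobenzoic acid | O=C(OC(=O)[C@]1(C)O[C@@H]1C)c1c(Cl)cc(Cl)cc1Cl | intermediate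
37 | (1(10)E,4Z)-8β-[(2R,3R)-2,3-dimethyloxirane-2-carbonyloxy]-3β-(4-methoxybenzyloxy)germacra-1(10),4,11(13)-trien-6α,12-olide | C=C1C(=O)O[C@@H]2/C=C(/C)[C@@H](OCc3ccc(OC)cc3)C/C=C(C)/C[C@@H](OC(=O)[C@]3(C)O[C@@H]3C)[C@@H]12 | intermediate
38 | (4Z)-1β,10α-epoxy-8β-[(2R,3R)-2,3-dimethyloxirane-2-carbonyloxy]-3β-(4-methoxybenzyloxy)germacra-4,11(13)-dien-6α,12-olide | C=C1C(=O)O[C@@H]2/C=C(/C)[C@@H](OCc3ccc(OC)cc3)C[C@H]3O[C@]3(C)C[C@@H](OC(=O)[C@]3(C)O[C@@H]3C)[C@@H]12 | intermediate
39 | CNP0268255.1, (4Z)-1β,10α-epoxy-3β-hydroxy-8β-[(2R,3R)-2,3-dimethyloxirane-2-carbonyloxy]germacra-4,11(13)-dien-6α,12-olide (1R,3S,6R,7R,8R,10R) | C=C1C(=O)O[C@@H]2/C=C(/C)[C@@H](O)C[C@H]3O[C@]3(C)C[C@@H](OC(=O)[C@]3(C)O[C@@H]3C)[C@@H]12 | target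

Total step count: 22 (steps 1–16 main line to 31, steps 17–19 for acid 35, steps 20–22 after the union).
Longest linear sequence: 19 steps (steps 1–16 and 20–22, from 1 to 39).

Steps most likely to fail

Step 9. The silyl-bearing terminus may slow the shift so that the free alkoxide fragments instead. The dienolate may also be protonated at the vinyl terminus (C12), or the β,γ-unsaturated ketone may drift into conjugation and lose the C7 configuration during work-up. The fallback sets out from 16 and comes back at 19 and runs the same rearrangement without any anion. Alcohol 16 is converted into its trimethylsilyl ether F1 (Me3SiCl, imidazole, DMF). This is heated in degassed toluene (sealed tube, about 200 °C), so that the neutral silyloxy-Cope rearrangement passes through the same chair and gives the ring-expanded trimethylsilyl dienol ether F2. This isolable enol ether is cleaved at −78 °C with buffered fluoride (Bu4NF, AcOH, THF), which delivers the proton to C7 under kinetic control and gives 19.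

Step 13. The basic peroxide medium may open the lactone; once the C8 hydroxyl is free the acyl group may close onto O8 instead of O6 (lactone migration), or the ring may stay open. The fallback sets out from 22 and comes back at 27 and oxidises silicon before any lactone exists. Diol 22 is tied up as the seven-membered 6,12-acetonide F3 (2,2-dimethoxypropane, pyridinium 4-toluenesulfonate). The same basic Fleming–Tamao oxidation on this base-stable acetal gives the 8β-alcohol F4. Silylation (t-BuMe2SiOTf, 2,6-lutidine) gives the silyl ether F5. Mild methanolysis of the acetonide (pyridinium 4-toluenesulfonate, MeOH) gives the 8-silyloxy 6,12-diol F6. TEMPO/PhI(OAc)2 then closes the lactone on the only free secondary hydroxyl and gives 27.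

Step 21. The E C1(10) alkene can turn through the ring and offer either face, so the peracid may deliver a mixture or mainly the 1α,10β oxirane; over-oxidation at C4=C5 is a lesser danger. The fallback sets out from 37 and arrives directly at 38, giving up substrate control for catalyst control. It is a Shi epoxidation with the D-fructose-derived ketone and KHSO5 (as 2KHSO5·KHSO4·K2SO4, K2CO3 buffer, MeCN/dimethoxymethane/H2O, 0 °C). Its spiro transition state oxidises E trisubstituted alkenes on the face that here corresponds to the (1R,10R) oxirane and so selects the reacting conformer; no new intermediate is involved.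

Further compounds
F1 | step 9 | trimethylsilyl ether of 16 | C[Si](C)(C)O[C@]1(/C(C=C)=C/[Si](C)(C)c2ccccc2)C=C(C)[C@@H](OCc2ccc(OC)cc2)C[C@@H]1C(C)=C
F2 | step 9 | ring-expanded trimethylsilyl dienol ether (6-trimethylsilyloxy-13-norgermacra-1(10),4,6,11-tetraene, 3β-OPMB, 8β-SiMe2Ph) | C[Si](C)(C)O/C1=C(/C=C)[C@H]([Si](C)(C)c2ccccc2)C/C(C)=C/C[C@H](OCc2ccc(OC)cc2)/C(C)=C\1
F3 | step 13 | 6,12-acetonide of diol 22 | CC1(C)O[C@@H]2/C=C(/C)[C@@H](OCc3ccc(OC)cc3)C/C=C(C)/C[C@@H]([Si](C)(C)c3ccccc3)[C@H]2CCO1
F4 | step 13 | 8β-hydroxy 6,12-acetonide | CC1(C)O[C@@H]2/C=C(/C)[C@@H](OCc3ccc(OC)cc3)C/C=C(C)/C[C@@H](O)[C@H]2CCO1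
F5 | step 13 | 8β-(tert-butyldimethylsilyloxy) 6,12-acetonide | CC1(C)O[C@@H]2/C=C(/C)[C@@H](OCc3ccc(OC)cc3)C/C=C(C)/C[C@@H](O[Si](C)(C)C(C)(C)C)[C@H]2CCO1
F6 | step 13 | 8β-(tert-butyldimethylsilyloxy)-3β-(4-methoxybenzyloxy)-13-norgermacra-1(10),4-diene-6α,12-diol | O[C@@H]1/C=C(/C)[C@@H](OCc2ccc(OC)cc2)C/C=C(C)/C[C@@H](O[Si](C)(C)C(C)(C)C)[C@H]1CCO
F0 | step 21 | none | none
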